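The 14-membered carbocycle is closed at C4–C5 (cembrane numbering, defined below). The C18 carboxyl on C4 stands γ,δ to C6–C7, so with a temporary C6=C7 alkene the ring bond is the retron of an Ireland–Claisen rearrangement. The precursor is a 14-membered lactone (C18 to the oxygen on C7) carrying a vinyl group on C7. One [3,3] shift converts lactone into carbocycle, forms C4–C5 and relays the configuration of the aldol-derived carbinol C7 to C4, next to C3 of the bridging oxolane. The lactone is assembled from a limonene-derived oxolane ketone and an aldol-derived sulfone by Z-selective Julia–Kocienski olefination and macrolactonisation.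

Key step: step 14

Remark on numbering: ring carbons are C1–C14. C1 carries C15 (the CMe2 carbon, methyls C16 and C17), whose oxygen bridges to C3 (oxolane ring O, C3, C2, C1, C15). C18 is the carboxyl on C4, C19 the carboxyl on C8, C20 the methyl on C12, and the alkene is C11=C12. The target is (1R,3S,4S,8R,11Z), with the C1 and C3 substituents trans on the oxolane.

Assumption: commercial (+)-limonene oxide is used as its cis/trans mixture, since both isomers converge in step 1.

**Left fragment (C1–C4, C12–C18, C20)**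

Step 1
Reactants: 1 (4R)-limonene 1,2-oxide
Product: 3 (3R)-6-oxo-3-(prop-1-en-2-yl)heptanal, via (1S,2S,4R)-limonene-1,2-diol 2 (not isolated)
Conditions: H5IO6, THF/H2O, 0 °C → rt
Reagents that add atoms: water O
Why: Periodic acid hydrolyses both epoxide isomers to the 1,2-diol and cleaves it (glycol cleavage) without touching the isopropenyl group, and the terpene stereocentre (later C1) is carried over unchanged.

Step 2
Reactants: 3 (3R)-6-oxo-3-(prop-1-en-2-yl)heptanal; 4 ethyl diazoacetate
Product: 5 ethyl (5R)-3,8-dioxo-5-(prop-1-en-2-yl)nonanoate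
Conditions: SnCl2 (10 mol%), CH2Cl2, rt
Reagents that add atoms: none
Why: Roskamp reaction, in which Lewis-acid-promoted addition of the diazoester to the aldehyde is followed by a 1,2-hydride shift with loss of N2 to give the β-keto ester, the methyl ketone being too unreactive to compete.

Step 3
Reactants: 5 ethyl (5R)-3,8-dioxo-5-(prop-1-en-2-yl)nonanoate
Product: 6 ethyl (3S,5R)-3-hydroxy-8-oxo-5-(prop-1-en-2-yl)nonanoate
Conditions: H2 (4 atm), RuCl2[(S)-BINAP] (1 mol%), EtOH, 50 °C
Reagents that add atoms: none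
Why: Noyori asymmetric hydrogenation, in which the chelating β-keto ester is reduced on the face dictated by (S)-BINAP to give the 3S carbinol (future C3), while the non-chelating methyl ketone and the unfunctionalised alkene are expected to remain.

Step 4
Reactants: 6 ethyl (3S,5R)-3-hydroxy-8-oxo-5-(prop-1-en-2-yl)nonanoate
Product: 7 ethyl 2-[(2S,4R)-5,5-dimethyl-4-(3-oxobutyl)oxolan-2-yl]acetate
Conditions: TsOH·H2O (cat.), CH2Cl2, rt
Reagents that add atoms: none
Why: Acid-catalysed Markovnikov hydroalkoxylation, in which protonation of the 1,1-disubstituted alkene gives a tertiary cation that the secondary hydroxyl captures in a 5-exo mode, so the C–O bond at the carbinol is not broken and both stereocentres are kept (trans across the oxolane).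

**Right fragment (C5–C11, C19)**

Step 5
Reactants: 8 (S)-4-benzyloxazolidin-2-one; 9 5-bromopentanoyl chloride
Product: 10 (S)-4-benzyl-3-(5-bromopentanoyl)oxazolidin-2-one
Conditions: n-BuLi, THF, −78 °C; then 9
Reagents that add atoms: none
Why: N-Acylation of the lithiated oxazolidinone by the acid chloride is fast at −78 °C and leaves the primary bromide untouched.

Step 6
Reactants: 10 (S)-4-benzyl-3-(5-bromopentanoyl)oxazolidin-2-one; 11 acrolein
Product: 13 (S)-4-benzyl-3-[(2S,3R)-2-(3-bromopropyl)-3-hydroxypent-4-enoyl]oxazolidin-2-one, via dibutylboron Z-enolate 12 (not isolated)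
Conditions: Bu2BOTf, iPr2NEt, CH2Cl2, −78 → 0 °C; acrolein, −78 → 0 °C; then pH 7 buffer, MeOH, 30% H2O2
Reagents that add atoms: dibutylboron triflate CCCCB(CCCC)OS(=O)(=O)C(F)(F)F (boron group present in 12 only)
Why: Evans syn aldol reaction, in which the Z boron enolate reacts through a Zimmerman–Traxler chair on the face away from the benzyl group and so sets C8 and the carbinol C7 (syn) in one step, the boron enolate being too weak a nucleophile to displace the remote bromide.

Step 7
Reactants: 13 (S)-4-benzyl-3-[(2S,3R)-2-(3-bromopropyl)-3-hydroxypent-4-enoyl]oxazolidin-2-one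
Product: 14 (2R,3R)-2-(3-bromopropyl)pent-4-ene-1,3-diol
Conditions: LiBH4, MeOH (1 equiv), THF, 0 °C
Reagents that add atoms: none
Why: Reductive cleavage of the imide (hydride attack at the exocyclic carbonyl, faster at 0 °C than reduction of the alkyl bromide) releases the auxiliary and gives the 1,3-diol without touching either stereocentre.

Step 8
Reactants: 14 (2R,3R)-2-(3-bromopropyl)pent-4-ene-1,3-diol
Product: 15 (3R,4R)-7-bromo-4-({[tert-butyl(dimethyl)silyl]oxy}methyl)hept-1-en-3-ol
Conditions: t-BuMe2SiCl, imidazole, CH2Cl2, 0 °C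
Reagents that add atoms: tert-butyldimethylsilyl chloride CC(C)(C)[Si](C)(C)Cl
Why: Silylation is selective for the primary hydroxyl (C19) over the hindered secondary allylic one on steric grounds.

Step 9
Reactants: 15 (3R,4R)-7-bromo-4-({[tert-butyl(dimethyl)silyl]oxy}methyl)hept-1-en-3-ol; 16 1-methyl-1H-tetrazole-5-thiol
Product: 17 (3R,4R)-4-({[tert-butyl(dimethyl)silyl]oxy}methyl)-7-[(1-methyl-1H-tetrazol-5-yl)sulfanyl]hept-1-en-3-ol
Conditions: K2CO3, acetone, rt
Reagents that add atoms: none
Why: SN2 S-alkylation of the soft thiolate by the primary bromide, under conditions too weakly basic for the free hydroxyl to compete.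

Step 10
Reactants: 17 (3R,4R)-4-({[tert-butyl(dimethyl)silyl]oxy}methyl)-7-[(1-methyl-1H-tetrazol-5-yl)sulfanyl]hept-1-en-3-ol
Product: 18 (3R,4R)-4-({[tert-butyl(dimethyl)silyl]oxy}methyl)-7-[(1-methyl-1H-tetrazol-5-yl)sulfonyl]hept-1-en-3-ol
Conditions: (NH4)6Mo7O24·4H2O (cat.), 30% H2O2, EtOH, 0 °C → rt
Reagents that add atoms: hydrogen peroxide OO
Why: Molybdate-catalysed peroxide oxidation takes the sulfide through the sulfoxide to the sulfone much faster than it attacks the monosubstituted alkene.

**Union and endgame**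

Step 11
Reactants: 7 ethyl 2-[(2S,4R)-5,5-dimethyl-4-(3-oxobutyl)oxolan-2-yl]acetate; 18 (3R,4R)-4-({[tert-butyl(dimethyl)silyl]oxy}methyl)-7-[(1-methyl-1H-tetrazol-5-yl)sulfonyl]hept-1-en-3-ol
Product: 19 ethyl (1R,3S,7R,8R,11Z)-19-(tert-butyldimethylsilyloxy)-3,15-epoxy-7-hydroxy-4,5-secocembra-5,11-dien-18-oate (seco ester)
Conditions: LiN(SiMe3)2 (2.2 equiv) added to 7 + 18, THF, −78 °C → rt
Reagents that add atoms: none
Why: Julia–Kocienski olefination of a methyl ketone, in which the lithiated 1-methyltetrazolyl sulfone adds to the ketone under kinetic control and Smiles rearrangement with loss of SO2 and the tetrazolone then gives the C11=C12 alkene with the Z geometry known for this sulfone class with alkyl methyl ketones, the second equivalent of base holding the C7 hydroxyl as a spectator alkoxide.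

Step 12
Reactants: 19 seco ester
Product: 20 (1R,3S,7R,8R,11Z)-19-(tert-butyldimethylsilyloxy)-3,15-epoxy-7-hydroxy-4,5-secocembra-5,11-dien-18-oic acid (seco acid)
Conditions: LiOH, THF/MeOH/H2O, rt; then 1 M HCl to pH 4
Reagents that add atoms: lithium hydroxide [Li+].[OH-]
Why: Saponification of the ethyl ester (acyl substitution by hydroxide) at room temperature leaves the silyl ether and the β-alkoxy linkage intact.

Step 13
Reactants: 20 seco acid
Product: 22 (1R,3S,7R,8R,11Z)-19-(tert-butyldimethylsilyloxy)-3,15-epoxy-4,5-secocembra-5,11-dien-18,7-olide (14-membered lactone with vinyl on C7), via 2,4,6-trichlorobenzoyl mixed anhydride 21 (not isolated)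
Conditions: 2,4,6-Cl3C6H2COCl, Et3N, THF, rt; then slow addition to DMAP, toluene, 80 °C (high dilution)
Reagents that add atoms: 2,4,6-trichlorobenzoyl chloride O=C(Cl)c1c(Cl)cc(Cl)cc1Cl (acyl group present in 21 only)
Why: Yamaguchi macrolactonisation, in which DMAP opens the mixed anhydride to an acylpyridinium that the C7 hydroxyl captures under high dilution with retention at C7, the unstrained 14-membered ring forming in preference to oligomers.

Step 14
Reactants: 22 14-membered lactone
Product: 25 (1R,3S,4S,6E,8S,11Z)-19-(tert-butyldimethylsilyloxy)-3,15-epoxycembra-6,11-dien-18-oic acid, via E-silyl ketene acetal 23 (not isolated), via trimethylsilyl ester 24 (not isolated)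
Conditions: LiN(iPr)2 added to 22 + Me3SiCl/Et3N, THF, −78 °C; then rt → 60 °C; 1 M HCl work-up
Reagents that add atoms: chlorotrimethylsilane C[Si](C)(C)Cl (silyl group present in 23 and 24 only)
Why: LiN(iPr)2 removes a C4 proton of 22 in the presence of Me3SiCl, so the enolate is trapped at once (before it can expel the C3 ring oxygen) as the E silyl ketene acetal 23, in which C3 is cis to the lactone oxygen as expected for kinetic HMPA-free enolisation and for the cisoid path of the large ring. On warming, 23 (an allyl vinyl ether, C4=C18–O–C7–C6=C5) undergoes the concerted suprafacial [3,3] shift that forms C4–C5 and breaks O–C7 to give silyl ester 24; this is the Ireland–Claisen rearrangement in its known lactone version, in which a lactone bearing an alkenyl group on its carbinol carbon becomes a carbocyclic acid. The six-membered transition state is bridged across C4 and C7 by the ten-atom tether C3–C2–C1–C14–C13–C12–C11–C10–C9–C8, so the 14-membered lactone ring (through C18 and O) is exchanged for the 14-membered carbocycle (through C5 and C6) by a ring-size-neutral reorganisation instead of an end-to-end macrocyclisation. The new stereocentre C4 is controlled by the carbinol C7 from step 6: in the chair with C8 pseudo-equatorial on C7 and C3 pseudo-axial on C4, the 7R centre delivers the vinyl terminus C5 to the face of C4 that gives 4S, with an E C6=C7 alkene as by-feature. The step needs a single ketene acetal geometry and chair over boat; the first is secured by the enolisation conditions, the second rests on the long flexible tether letting the allyl vinyl ether follow its intrinsic chair preference, and no second enolisable site exists because C19 is held as a silyl ether. Acidic work-up hydrolyses 24 to 25, and C1, C3 and C8 are untouched.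

Step 15
Reactants: 25 (1R,3S,4S,6E,8S,11Z)-19-(tert-butyldimethylsilyloxy)-3,15-epoxycembra-6,11-dien-18-oic acid
Product: 26 (1R,3S,4S,8R,11Z)-19-(tert-butyldimethylsilyloxy)-3,15-epoxycembr-11-en-18-oic acid
Conditions: 2-O2NC6H4SO2NHNH2, Et3N, CH2Cl2, rt
Reagents that add atoms: none
Why: Diimide reduction, in which concerted syn transfer of two hydrogens from HN=NH is much faster to the disubstituted C6=C7 alkene than to the trisubstituted C11=C12 alkene, and no stereocentre is involved.

Step 16
Reactants: 26 (1R,3S,4S,8R,11Z)-19-(tert-butyldimethylsilyloxy)-3,15-epoxycembr-11-en-18-oic acid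
Product: 27 (1R,3S,4S,8R,11Z)-3,15-epoxycembr-11-ene-18,19-dioic acid (CNP0115244.1)
Conditions: CrO3, H2SO4, acetone/H2O, 0 °C
Reagents that add atoms: chromium trioxide O=[Cr](=O)=O; water O
Why: Jones oxidation, in which the aqueous acid of the reagent removes the primary silyl ether and chromic acid takes the liberated C19 alcohol through the aldehyde hydrate to the carboxylic acid, while the trisubstituted alkene, the oxolane and the C4 and C8 stereocentres are not affected in cold acetone.

**Compound list**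

1 | (4R)-limonene 1,2-oxide, (+)-limonene oxide, cis/trans mixture at the epoxide carbons | CC(=C)[C@@H]1CCC2(C)OC2C1 | starting material
2 | (1S,2S,4R)-limonene-1,2-diol | CC(=C)[C@@H]1CC[C@](C)(O)[C@@H](O)C1 | intermediate (not isolated)
3 | (3R)-6-oxo-3-(prop-1-en-2-yl)heptanal | CC(=O)CC[C@H](CC=O)C(C)=C | intermediate
4 | ethyl diazoacetate | CCOC(=O)C=[N+]=[N-] | starting material
5 | ethyl (5R)-3,8-dioxo-5-(prop-1-en-2-yl)nonanoate | CCOC(=O)CC(=O)C[C@@H](CCC(C)=O)C(C)=C | intermediate
6 | ethyl (3S,5R)-3-hydroxy-8-oxo-5-(prop-1-en-2-yl)nonanoate | CCOC(=O)C[C@@H](O)C[C@@H](CCC(C)=O)C(C)=C | intermediate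
7 | ethyl 2-[(2S,4R)-5,5-dimethyl-4-(3-oxobutyl)oxolan-2-yl]acetate (substituents trans) | CCOC(=O)C[C@@H]1C[C@@H](CCC(C)=O)C(C)(C)O1 | intermediate
8 | (S)-4-benzyloxazolidin-2-one | O=C1N[C@@H](Cc2ccccc2)CO1 | starting material
9 | 5-bromopentanoyl chloride | O=C(Cl)CCCCBr | starting material
10 | (S)-4-benzyl-3-(5-bromopentanoyl)oxazolidin-2-one | O=C(CCCCBr)N1[C@@H](Cc2ccccc2)COC1=O | intermediate
11 | acrolein | C=CC=O | starting material
12 | dibutylboron Z-enolate of 10 | CCCCB(CCCC)O/C(=C\CCCBr)N1[C@@H](Cc2ccccc2)COC1=O | intermediate (not isolated)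
13 | (S)-4-benzyl-3-[(2S,3R)-2-(3-bromopropyl)-3-hydroxypent-4-enoyl]oxazolidin-2-one | C=C[C@@H](O)[C@H](CCCBr)C(=O)N1[C@@H](Cc2ccccc2)COC1=O | intermediate
14 | (2R,3R)-2-(3-bromopropyl)pent-4-ene-1,3-diol | C=C[C@@H](O)[C@H](CCCBr)CO | intermediate
15 | (3R,4R)-7-bromo-4-({[tert-butyl(dimethyl)silyl]oxy}methyl)hept-1-en-3-ol | C=C[C@@H](O)[C@H](CCCBr)CO[Si](C)(C)C(C)(C)C | intermediate
16 | 1-methyl-1H-tetrazole-5-thiol | Cn1nnnc1S | starting material
17 | (3R,4R)-4-({[tert-butyl(dimethyl)silyl]oxy}methyl)-7-[(1-methyl-1H-tetrazol-5-yl)sulfanyl]hept-1-en-3-ol | C=C[C@@H](O)[C@H](CCCSc1nnnn1C)CO[Si](C)(C)C(C)(C)C | intermediate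
18 | (3R,4R)-4-({[tert-butyl(dimethyl)silyl]oxy}methyl)-7-[(1-methyl-1H-tetrazol-5-yl)sulfonyl]hept-1-en-3-ol | C=C[C@@H](O)[C@H](CCCS(=O)(=O)c1nnnn1C)CO[Si](C)(C)C(C)(C)C | intermediate
19 | ethyl 2-[(2S,4R)-4-[(3Z,7R,8R)-7-({[tert-butyl(dimethyl)silyl]oxy}methyl)-8-hydroxy-3-methyldeca-3,9-dien-1-yl]-5,5-dimethyloxolan-2-yl]acetate (seco ester) | CCOC(=O)C[C@@H]1C[C@@H](CC/C(C)=C\CC[C@H](CO[Si](C)(C)C(C)(C)C)[C@H](O)C=C)C(C)(C)O1 | intermediate
20 | 2-[(2S,4R)-4-[(3Z,7R,8R)-7-({[tert-butyl(dimethyl)silyl]oxy}methyl)-8-hydroxy-3-methyldeca-3,9-dien-1-yl]-5,5-dimethyloxolan-2-yl]acetic acid (seco acid) | OC(=O)C[C@@H]1C[C@@H](CC/C(C)=C\CC[C@H](CO[Si](C)(C)C(C)(C)C)[C@H](O)C=C)C(C)(C)O1 | intermediate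
21 | mixed anhydride of 20 with 2,4,6-trichlorobenzoic acid | O=C(OC(=O)C[C@@H]1C[C@@H](CC/C(C)=C\CC[C@H](CO[Si](C)(C)C(C)(C)C)[C@H](O)C=C)C(C)(C)O1)c1c(Cl)cc(Cl)cc1Cl | intermediate (not isolated)
22 | 14-membered lactone of 20 (C18 carbonyl to O on C7; vinyl on C7; 1R,3S,7R,8R,11Z) | O=C1C[C@@H]2C[C@@H](CC/C(C)=C\CC[C@H](CO[Si](C)(C)C(C)(C)C)[C@H](O1)C=C)C(C)(C)O2 | intermediate
23 | E trimethylsilyl ketene acetal of 22 (C4=C18, C3 cis to the ring oxygen) | C[Si](C)(C)O/C1=C/[C@@H]2C[C@@H](CC/C(C)=C\CC[C@H](CO[Si](C)(C)C(C)(C)C)[C@H](O1)C=C)C(C)(C)O2 | intermediate (not isolated)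
24 | trimethylsilyl ester of 25 | C/C1=C/CC[C@H](CO[Si](C)(C)C(C)(C)C)/C=C/C[C@H](C(=O)O[Si](C)(C)C)[C@@H]2C[C@@H](CC1)C(C)(C)O2 | intermediate (not isolated)
25 | (1R,3S,4S,6E,8S,11Z)-19-(tert-butyldimethylsilyloxy)-3,15-epoxycembra-6,11-dien-18-oic acid | C/C1=C/CC[C@H](CO[Si](C)(C)C(C)(C)C)/C=C/C[C@H](C(=O)O)[C@@H]2C[C@@H](CC1)C(C)(C)O2 | intermediate
26 | (1R,3S,4S,8R,11Z)-19-(tert-butyldimethylsilyloxy)-3,15-epoxycembr-11-en-18-oic acid | C/C1=C/CC[C@H](CO[Si](C)(C)C(C)(C)C)CCC[C@H](C(=O)O)[C@@H]2C[C@@H](CC1)C(C)(C)O2 | intermediate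
27 | (1R,3S,4S,8R,11Z)-3,15-epoxycembr-11-ene-18,19-dioic acid (CNP0115244.1) | C/C1=C/CC[C@H](C(=O)O)CCC[C@H](C(=O)O)[C@@H]2C[C@@H](CC1)C(C)(C)O2 | target

Total step count: 16 (steps 1–4 left fragment, 5–10 right fragment, 11–16 union and endgame).
Longest linear sequence: 12 steps (5–10, then 11–16).

**Steps most likely to fail**

1. Step 14 (key step). The rearrangement may run through a boat-like transition state or through the other ketene acetal geometry, which would deliver C5 to the wrong face of C4. Fallback, from 20 back to 25: Mitsunobu macrolactonisation of 20 (PPh3, diisopropyl azodicarboxylate, toluene, high dilution) would close the ring with inversion at C7 to the C7-epimeric 14-membered lactone F1. If 22 turns out to rearrange through the boat, F1 would be rearranged under the conditions of step 14. If the ketene acetal geometry is at fault, F1 would be enolised in THF/DMPU to the other geometry (C3 trans to the ring oxygen), trapped with Me3SiCl and warmed. In either case the inverted carbinol is paired with the inverted facial demand, which should again lead to the 4S acid 25.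

2. Step 11. Z/E control in the addition–elimination sequence may be poor, or the sulfonyl anion may enolise the methyl ketone. Fallback, from 7 and 15 back to 19: the Z alkene would instead be made by a stereoretentive sp3–sp2 cross-coupling.
   - From 7, Baeyer–Villiger oxidation (CF3CO3H, Na2HPO4, CH2Cl2) should give ethyl 2-[(2S,4R)-4-(2-acetoxyethyl)-5,5-dimethyloxolan-2-yl]acetate F2.
   - Ethanolysis (K2CO3, EtOH) would give ethyl 2-[(2S,4R)-4-(2-hydroxyethyl)-5,5-dimethyloxolan-2-yl]acetate F3, and iodination (I2, PPh3, imidazole) ethyl 2-[(2S,4S)-4-(2-iodoethyl)-5,5-dimethyloxolan-2-yl]acetate F4.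
   - From 15, the amine N-oxide variant of the Kornblum oxidation (Me3NO, DMSO) would give the aldehyde, held as its lactol (5R,6R)-5-({[tert-butyl(dimethyl)silyl]oxy}methyl)-6-ethenyloxan-2-ol F5.
   - Wittig olefination of F5 with Ph3P=C(I)CH3 (from ethyltriphenylphosphonium iodide, n-BuLi, I2, then NaN(SiMe3)2, THF, −78 °C) should give the Z vinyl iodide (3R,4R,7Z)-4-({[tert-butyl(dimethyl)silyl]oxy}methyl)-8-iodonona-1,7-dien-3-ol F6.
   - Zinc insertion into F4 (Zn dust, LiCl, THF) and Negishi coupling with F6 (Pd(OAc)2, SPhos, THF) would then return to 19 with retention of the alkene geometry.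

3. Step 3. The ruthenium catalyst may hydrogenate or migrate the isopropenyl double bond, or enantioface control may be incomplete. Fallback, from 3 back to 6 (replacing steps 2 and 3): a chelation-controlled titanium acetate aldol of aldehyde 3 with (S)-3-acetyl-4-(propan-2-yl)-1,3-thiazolidine-2-thione (TiCl4, iPr2NEt, CH2Cl2, −78 °C) would set the 3S carbinol by auxiliary control without hydrogen gas. It would give (4S)-3-[(3S,5R)-3-hydroxy-8-oxo-5-(prop-1-en-2-yl)nonanoyl]-4-(propan-2-yl)-1,3-thiazolidine-2-thione F7, and ethanolysis (EtOH, imidazole) would return to 6.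

Further compounds
F1 | step 14 | C7 epimer of lactone 22 (1R,3S,7S,8R,11Z) | O=C1C[C@@H]2C[C@@H](CC/C(C)=C\CC[C@H](CO[Si](C)(C)C(C)(C)C)[C@@H](O1)C=C)C(C)(C)O2
F2 | step 11 | ethyl 2-[(2S,4R)-4-(2-acetoxyethyl)-5,5-dimethyloxolan-2-yl]acetate | CCOC(=O)C[C@@H]1C[C@@H](CCOC(C)=O)C(C)(C)O1
F3 | step 11 | ethyl 2-[(2S,4R)-4-(2-hydroxyethyl)-5,5-dimethyloxolan-2-yl]acetate | CCOC(=O)C[C@@H]1C[C@@H](CCO)C(C)(C)O1
F4 | step 11 | ethyl 2-[(2S,4S)-4-(2-iodoethyl)-5,5-dimethyloxolan-2-yl]acetate | CCOC(=O)C[C@@H]1C[C@@H](CCI)C(C)(C)O1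
F5 | step 11 | (5R,6R)-5-({[tert-butyl(dimethyl)silyl]oxy}methyl)-6-ethenyloxan-2-ol (lactol, anomeric mixture) | OC1CC[C@H](CO[Si](C)(C)C(C)(C)C)[C@@H](C=C)O1
F6 | step 11 | (3R,4R,7Z)-4-({[tert-butyl(dimethyl)silyl]oxy}methyl)-8-iodonona-1,7-dien-3-ol | C=C[C@@H](O)[C@H](CC/C=C(/C)I)CO[Si](C)(C)C(C)(C)C
F7 | step 3 | (4S)-3-[(3S,5R)-3-hydroxy-8-oxo-5-(prop-1-en-2-yl)nonanoyl]-4-(propan-2-yl)-1,3-thiazolidine-2-thione | CC(C)[C@H]1CSC(=S)N1C(=O)C[C@@H](O)C[C@@H](CCC(C)=O)C(C)=C
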